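**Plan**
1. Locants follow phenanthrene numbering: ring A = C1–C4, C4a, C10a (dienone); ring D = C4a, C4b, C8a, C9, C10, C10a; ring E = C4b–C8a (arene); ring B = oxazolidine (N on C3, O on C4); ring C = pyrrolidine.
2. Retrosynthesis: remove the C8–O triflate; cut ring D at C4a–C4b and C8a–C9 together, giving a ring E aryne and the diene C9=C10–C10a=C4a (bis-silyl ketene acetal of a tricyclic ABC acid); cut the N,O-aminal to 4-aminobutanal acetal and a 3-alkoxy p-quinol; cut C4–O (dearomatisation) to a resorcinol with a lactate tether on O3.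
3. Forward: the arene (future ring A) receives its C10–C9 chain as a benzofuranone, then the tether; iodane dearomatisation gives ring A plus a temporary dioxanone; amine exchange and acetalisation close ring C, then ring B; the aryne Diels–Alder reaction closes ring D last; triflate hydrolysis ends the route.
4. Enabling feature: the C10a=C4a enone bond of ring A sits next to the C10 methylene and C9 carboxyl, so the acid is a latent 1,1-dioxygenated diene with C4a as its nucleophilic end; ring E carries its C8 oxygen next to C8a, so a 3-oxygenated aryne C4b≡C8a is polarised to take C4a at C4b and C9 at C8a.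
5. Stereochemistry: C4 (R) comes by 1,4-induction from an enantiopure 2-aryloxypropanoate tether (set by enantioselective copper-carbene O–H insertion), which then leaves as lactate; the aminal carbon (S) is set under thermodynamic control by C4.

Key step: step 11

Assumption: the 9-oxo/10-methylene form drawn for the target is taken as its resting tautomer, so the 9-hydroxy (naphthol) form, where it arises, is expected to ketonise to it.

**Step 1**
Reactants: 1 2,4-dihydroxy-3-methoxybenzaldehyde
Product: 2 2-methoxy-4-methylbenzene-1,3-diol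
Conditions: H2 (3 bar), 10% Pd/C, AcOH, cat. HCl, 50 °C
Reagents that add atoms: none
Why: Catalytic hydrogenolysis of an ortho/para-hydroxybenzaldehyde (benzylic alcohol, then loss of water through the quinone methide) should give the methyl group without touching ring or ethers; no stereocentre.

**Step 2**
Reactants: 2 2-methoxy-4-methylbenzene-1,3-diol; 3 glyoxylic acid (monohydrate)
Product: 5 6-hydroxy-7-methoxy-5-methyl-1-benzofuran-2(3H)-one, via mandelic acid 4 (not isolated)
Conditions: NaOH (aq), 0 → 23 °C; HCl to pH 1; then H2 (3 bar), 10% Pd/C, AcOH, cat. H2SO4, 60 °C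
Reagents that add atoms: none
Why: Hydroxyalkylation (electrophilic aromatic substitution) of the resorcinol dianion by glyoxylate should go to the only position ortho/para to both hydroxyls, and hydrogenolysis of the benzylic C–OH followed by lactonisation onto the neighbouring phenol leaves the other phenol as the only free one; the carbinol centre of 4 is removed.

**Step 3**
Reactants: 6 methyl 2-methyl-3-oxobutanoate
Product: 7 methyl 2-diazopropanoate
Conditions: 4-acetamidobenzenesulfonyl azide (1.2 equiv), DBU (1.5 equiv), MeCN, 0 → 23 °C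
Reagents that add atoms: 4-acetamidobenzenesulfonyl azide, CC(=O)Nc1ccc(cc1)S(=O)(=O)N=[N+]=[N-]
Why: Regitz diazo transfer to the 2-substituted acetoacetate with loss of the acetyl group (deacylative diazo transfer) is the standard entry to 2-diazopropanoates.

**Step 4**
Reactants: 5 benzofuranone phenol; 7 methyl 2-diazopropanoate
Product: 8 methyl 2-[(7-methoxy-5-methyl-2-oxo-2,3-dihydro-1-benzofuran-6-yl)oxy]propanoate
Conditions: CuCl (5 mol%), Na[B(3,5-(CF3)2C6H3)4] (6 mol%), 7,7′-bis(4-phenyl-4,5-dihydrooxazol-2-yl)-1,1′-spirobiindane (6 mol%, antipode giving the tether enantiomer needed in step 6), 5 Å MS, CH2Cl2, 25 °C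
Reagents that add atoms: none
Why: Enantioselective copper-carbene O–H insertion into a phenol (oxonium ylide, then ligand-controlled proton shift) is known for 2-diazopropanoates; the neutral conditions avoid the enolate of the acidic benzofuranone CH2, and the ligand antipode sets the new centre (either antipode is available, so the tether can be matched to the sense of induction in step 6).

**Step 5**
Reactants: 8 aryloxypropanoate lactone
Product: 9 2-[4-(carboxymethyl)-3-hydroxy-2-methoxy-6-methylphenoxy]propanoic acid
Conditions: LiOH·H2O (4 equiv), THF–H2O, 0 → 23 °C; 1 M HCl to pH 2, 0 °C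
Reagents that add atoms: lithium hydroxide, [Li+].[OH-]
Why: Saponification opens the aryl lactone (freeing the phenol para to the methyl carbon) and cleaves the methyl ester; the α-aryloxy centre is kept because the carboxylate does not enolise under these cold conditions.

**Step 6**
Reactants: 9 phenol diacid with chiral tether (the enantiomer that gives C4 as R)
Product: 10 2-[(8aR)-5-methoxy-3,8a-dimethyl-2,6-dioxo-2,3,6,8a-tetrahydro-1,4-benzodioxin-7-yl]acetic acid
Conditions: PhI(OCOCF3)2 (1.1 equiv), CH2Cl2–(CF3)2CHOH, −40 → 0 °C
Reagents that add atoms: none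
Why: Tether-directed oxidative dearomatisation with trivalent iodine (known for lactic-acid-tethered 4-alkylresorcinols): the tethered carboxylate attacks the para carbon C4 as iodobenzene leaves, through a boat-like 1,4-dioxan-2-one in which the tether methyl takes the bowsprit position away from the C4 methyl, so the choice of tether enantiomer should set C4.

**Step 7**
Reactants: 10 dioxanone dienone acid; 11 4,4-diethoxybutan-1-amine
Product: 13 2-[(3R)-4-[(4,4-diethoxybutyl)amino]-3-hydroxy-5-methoxy-3-methyl-6-oxocyclohexa-1,4-dien-1-yl]acetic acid, via p-quinol diacid 12 (not isolated)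
Conditions: LiOH·H2O (3.2 equiv), THF–H2O, 0 °C; then 11 (2 equiv), 23 → 40 °C; 1 M HCl to pH 3–4, 0 °C
Reagents that add atoms: none
Why: Hydroxide opens the α-alkoxy lactone at the acyl carbon and frees the tertiary C4 alcohol, then conjugate addition–elimination of the primary amine at C3 of the vinylogous ester expels the lactate alkoxide and gives the vinylogous amide (addition at the C–H β-carbon C4a is reversible); C4 is not involved.

**Step 8**
Reactants: 13 vinylogous amide acetal
Product: 14 2-[(3aS,4aR)-8-methoxy-4a-methyl-7-oxo-1,2,3,3a,4a,7-hexahydropyrrolo[2,1-b][1,3]benzoxazol-6-yl]acetic acid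
Conditions: TsOH·H2O (10 mol%), 4 Å MS, CH2Cl2, 23 °C
Reagents that add atoms: none
Why: Acid-catalysed N,O-acetalisation through a cyclic N-acyliminium-type ion: the nitrogen closes ring C on the ionised acetal and the C4 hydroxyl closes ring B; the aminal centre equilibrates and is set by C4, whose methyl is pseudo-axial on the oxazolidine so that the pyrrolidine CH2 takes the other face (H syn to methyl, S).

**Step 9**
Reactants: 15 5-methoxybenzene-1,3-diol
Product: 16 2-iodo-5-methoxybenzene-1,3-diol
Conditions: I2 (1.0 equiv), NaHCO3 (1.1 equiv), H2O–THF, 0 °C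
Reagents that add atoms: iodine, [I][I]
Why: Electrophilic iodination of the resorcinol as its phenoxide under aqueous hydrogencarbonate should go to C2 between the two hydroxyls, which is also para to the methoxy group.

**Step 10**
Reactants: 16 2-iodo-5-methoxybenzene-1,3-diol
Product: 17 2-iodo-5-methoxy-1,3-phenylene bis(trifluoromethanesulfonate)
Conditions: (CF3SO2)2O (2.3 equiv), pyridine, CH2Cl2, 0 °C
Reagents that add atoms: trifluoromethanesulfonic anhydride, O=S(=O)(OS(=O)(=O)C(F)(F)F)C(F)(F)F
Why: O-Sulfonylation of both phenols gives a 2-iodoaryl triflate (aryne precursor) whose second triflate serves as protecting group for the future C8 oxygen.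

**Step 11**
Reactants: 14 tricyclic aminal acid; 17 iodo bis-triflate
Product: 21 C8 trifluoromethanesulfonate of the target (9-oxo form), via bis(silyl) ketene acetal 18 (not isolated), via aryne 19 (not isolated), via cycloadduct 20 (not isolated)
Conditions: LiN(SiMe3)2 (2.2 equiv), Me3SiCl (2.5 equiv), THF, −78 °C; volatiles off; then 17 (2 equiv), Me3SiCH2MgCl (2.1 equiv), THF, −78 → 0 °C; aq. citric acid, 23 °C
Reagents that add atoms: none
Why: Silylation–enolisation of the acid with in situ trapping gives the 1,1-bis(silyloxy)diene 18 (C9=C10–C10a=C4a), iodine–magnesium exchange on 17 with loss of MgCl(OTf) gives aryne 19, and the two combine in an asynchronous Diels–Alder reaction in which the nucleophilic diene terminus C4a bonds first; on acidic work-up the bis(silyl) ketal of 20 collapses to the C9 ketone and the C4a hydrogen moves to C10 through the dienol, giving 21. The closest known reaction types are the [4+2] cycloaddition of arynes with 1-oxygenated 1,3-dienes and the addition of arynes to ketene silyl acetals. Ring D is the only ring closed, by an intermolecular [4+2] cycloaddition that forms C4a–C4b and C8a–C9 in one operation. The one new stereocentre (C4a in 20) is erased by the tautomerisation, so no facial control is needed, and C4 and the aminal carbon are not touched. The step needs regioselectivity and [4+2] over [2+2] periselectivity: the triflyloxy group next to C8a distorts the aryne so that C4a adds at the distal carbon C4b and the charge developing at C8a lies beside the withdrawing oxygen before it closes on C9, and the s-cis diene is reachable because C4a carries only hydrogen. Trapping with Me3SiCl at −78 °C keeps the ester enolate from expelling the C4 oxygen (vinylogous β-elimination).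

**Step 12**
Reactants: 21 C8 triflate
Product: 22 the target
Conditions: Et4NOH (aq, 3 equiv), 1,4-dioxane, 23 °C; then pH 6 phosphate buffer
Reagents that add atoms: none
Why: Hydroxide cleaves the aryl triflate at sulfur (the ortho carbonyl makes the phenoxide a good leaving group) and frees the C8 phenol; the delocalised enolate of the product is reprotonated on buffering and neither stereocentre is involved.

**Compound list**
1 | 2,4-dihydroxy-3-methoxybenzaldehyde | COc1c(O)ccc(C=O)c1O | starting material
2 | 2-methoxy-4-methylbenzene-1,3-diol | COc1c(O)ccc(C)c1O | intermediate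
3 | glyoxylic acid (oxoacetic acid, used as monohydrate) | O=CC(=O)O | starting material
4 | 2-(2,4-dihydroxy-3-methoxy-5-methylphenyl)-2-hydroxyacetic acid (racemic, not isolated) | OC(C(=O)O)c1cc(C)c(O)c(OC)c1O | intermediate
5 | 6-hydroxy-7-methoxy-5-methyl-1-benzofuran-2(3H)-one | O=C1Cc2cc(C)c(O)c(OC)c2O1 | intermediate
6 | methyl 2-methyl-3-oxobutanoate | COC(=O)C(C)C(C)=O | starting material
7 | methyl 2-diazopropanoate | COC(=O)C(C)=[N+]=[N-] | intermediate
8 | methyl 2-[(7-methoxy-5-methyl-2-oxo-2,3-dihydro-1-benzofuran-6-yl)oxy]propanoate (one enantiomer; tether drawn without its configuration here and in 9, 10, 12 and F4–F7) | O=C1Cc2cc(C)c(OC(C)C(=O)OC)c(OC)c2O1 | intermediate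
9 | 2-[4-(carboxymethyl)-3-hydroxy-2-methoxy-6-methylphenoxy]propanoic acid | OC(=O)Cc1cc(C)c(OC(C)C(=O)O)c(OC)c1O | intermediate
10 | 2-[(8aR)-5-methoxy-3,8a-dimethyl-2,6-dioxo-2,3,6,8a-tetrahydro-1,4-benzodioxin-7-yl]acetic acid | COC1=C2OC(C)C(=O)O[C@]2(C)C=C(CC(=O)O)C1=O | intermediate
11 | 4,4-diethoxybutan-1-amine | NCCCC(OCC)OCC | starting material
12 | 2-{[(6R)-4-(carboxymethyl)-6-hydroxy-2-methoxy-6-methyl-3-oxocyclohexa-1,4-dien-1-yl]oxy}propanoic acid (not isolated) | COC1=C(OC(C)C(=O)O)[C@](C)(O)C=C(CC(=O)O)C1=O | intermediate
13 | 2-[(3R)-4-[(4,4-diethoxybutyl)amino]-3-hydroxy-5-methoxy-3-methyl-6-oxocyclohexa-1,4-dien-1-yl]acetic acid | COC1=C(NCCCC(OCC)OCC)[C@](C)(O)C=C(CC(=O)O)C1=O | intermediate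
14 | 2-[(3aS,4aR)-8-methoxy-4a-methyl-7-oxo-1,2,3,3a,4a,7-hexahydropyrrolo[2,1-b][1,3]benzoxazol-6-yl]acetic acid | COC1=C2N3CCC[C@@H]3O[C@]2(C)C=C(CC(=O)O)C1=O | intermediate
15 | 5-methoxybenzene-1,3-diol | COc1cc(O)cc(O)c1 | starting material
16 | 2-iodo-5-methoxybenzene-1,3-diol | COc1cc(O)c(I)c(O)c1 | intermediate
17 | 2-iodo-5-methoxy-1,3-phenylene bis(trifluoromethanesulfonate) | COc1cc(OS(=O)(=O)C(F)(F)F)c(I)c(OS(=O)(=O)C(F)(F)F)c1 | intermediate
18 | (3aS,4aR)-6-[2,2-bis(trimethylsilyloxy)ethenyl]-8-methoxy-4a-methyl-2,3,3a,4a-tetrahydro-1H-pyrrolo[2,1-b][1,3]benzoxazol-7-one (not isolated) | COC1=C2N3CCC[C@@H]3O[C@]2(C)C=C(C=C(O[Si](C)(C)C)O[Si](C)(C)C)C1=O | intermediate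
19 | 1,2-didehydro-5-methoxy-3-(trifluoromethanesulfonyloxy)benzene (aryne, not isolated) | COC1=CC#CC(OS(=O)(=O)C(F)(F)F)=C1 | intermediate
20 | Diels–Alder adduct: as 21 but with C9 as C(OSiMe3)2, a C10=C10a double bond and an sp3 C4a–H of either configuration; C4 R, aminal carbon S (not isolated) | COC1=C2N3CCC[C@@H]3O[C@]2(C)C2C(=CC(O[Si](C)(C)C)(O[Si](C)(C)C)c3c(OS(=O)(=O)C(F)(F)F)cc(OC)cc32)C1=O | intermediate
21 | (4R)-2,6-dimethoxy-4-methyl-1,9-dioxo-4,10-dihydrophenanthren-8-yl trifluoromethanesulfonate with pyrrolidine N on C3 and its (S)-C2′ joined through oxygen to C4 | COC1=C2N3CCC[C@@H]3O[C@]2(C)C2=C(CC(=O)c3c(OS(=O)(=O)C(F)(F)F)cc(OC)cc32)C1=O | intermediate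
22 | (4R)-8-hydroxy-2,6-dimethoxy-4-methyl-4,10-dihydrophenanthrene-1,9-dione with pyrrolidine N on C3 and its (S)-C2′ joined through oxygen to C4 (oxazolidine ring B) | COC1=C2N3CCC[C@@H]3O[C@]2(C)C2=C(CC(=O)c3c(O)cc(OC)cc32)C1=O | target

**Step count and risks**
Total steps: 12. Longest linear sequence: 9 steps (1, 2, 4, 5, 6, 7, 8, 11, 12, from compound 1).

Step 11. What may go wrong: [2+2] addition of the aryne across the C9=C10 ketene acetal bond in place of the [4+2] mode, and vinylogous β-elimination of the C4 oxygen during enolisation. Fallback (from 14 and 16, back at 22): 14 is esterified with one hydroxyl of 16 (DCC, DMAP, CH2Cl2) to the 3-hydroxy-2-iodo-5-methoxyphenyl ester F1. Iodine–magnesium exchange (i-PrMgCl·LiCl, THF, −78 → 0 °C) then triggers a 1,3-shift of the acyl group from oxygen to the metalated carbon (anionic Fries-type rearrangement), giving the 2,6-dihydroxy-4-methoxyphenyl ketone F2 with C8a–C9 in place. One of the two equivalent phenols is triflated (PhNTf2, Et3N) to the mono-triflate F3. An intramolecular Heck reaction (Pd(OAc)2, PPh3, Et3N, DMF, 80 °C) joins C4b to the β-carbon C4a of the ring A enone, closing ring D and giving 22 directly after double-bond shift.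

Step 6. What may go wrong: poor facial selectivity of the tethered carboxylate (weak 1,4-induction), or its capture at the methoxy-bearing ortho carbon. Fallback (from 9, back at 12): the phenolate of 9 is oxygenated with singlet oxygen (KHSO5 as 2KHSO5·KHSO4·K2SO4, NaHCO3, MeCN–H2O), which adds para to the phenol and gives the C4 hydroperoxide F4 as both epimers. Reduction with Me2S gives 12 together with its C4 epimer F5. These are diastereomers through the lactate centre and are separated by crystallisation or chromatography; 12 then enters step 7 at the amine addition.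

Step 4. What may go wrong: slow insertion at the doubly ortho-substituted phenol (carbene lost by 1,2-hydride shift) or low enantioselectivity. Fallback (from 5 and 7, back at 9): Rh2(OAc)4-catalysed O–H insertion gives the racemic ester, that is 8 together with its enantiomer F6. Saponification as in step 5 gives the racemic diacid, 9 together with its enantiomer F7. This is resolved by crystallisation of the salt with 1-phenylethylamine (whichever enantiomer leaves acid 9 in the crystals), and free 9 rejoins the route at step 6.

**Further compounds**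
F1 | step 11 | 3-hydroxy-2-iodo-5-methoxyphenyl ester of acid 14 | COC1=C2N3CCC[C@@H]3O[C@]2(C)C=C(CC(=O)Oc2cc(OC)cc(O)c2I)C1=O
F2 | step 11 | 1-(2,6-dihydroxy-4-methoxyphenyl)-2-(tricyclic ring A unit of 14)ethanone | COC1=C2N3CCC[C@@H]3O[C@]2(C)C=C(CC(=O)c2c(O)cc(OC)cc2O)C1=O
F3 | step 11 | mono(trifluoromethanesulfonate) of F2 | COC1=C2N3CCC[C@@H]3O[C@]2(C)C=C(CC(=O)c2c(O)cc(OC)cc2OS(=O)(=O)C(F)(F)F)C1=O
F4 | step 6 | 2-{[4-(carboxymethyl)-6-hydroperoxy-2-methoxy-6-methyl-3-oxocyclohexa-1,4-dien-1-yl]oxy}propanoic acid (both C6 epimers) | COC1=C(OC(C)C(=O)O)C(C)(OO)C=C(CC(=O)O)C1=O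
F5 | step 6 | 2-{[(6S)-4-(carboxymethyl)-6-hydroxy-2-methoxy-6-methyl-3-oxocyclohexa-1,4-dien-1-yl]oxy}propanoic acid (C6 epimer of 12) | COC1=C(OC(C)C(=O)O)[C@@](C)(O)C=C(CC(=O)O)C1=O
F6 | step 4 | methyl 2-[(7-methoxy-5-methyl-2-oxo-2,3-dihydro-1-benzofuran-6-yl)oxy]propanoate (enantiomer of 8) | O=C1Cc2cc(C)c(OC(C)C(=O)OC)c(OC)c2O1
F7 | step 4 | 2-[4-(carboxymethyl)-3-hydroxy-2-methoxy-6-methylphenoxy]propanoic acid (enantiomer of 9) | OC(=O)Cc1cc(C)c(OC(C)C(=O)O)c(OC)c1O
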